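The rate constants are invented; the run is a simulation.

**Target as gauge.** Target leaves complex A by a first-order step, so its rate of formation reads the concentration of complex A, [A]. The same concentration gives the catalyst's split between complex A and the dimer. Catalyst held as dimer over catalyst held as complex A equals [A]/A\*, where A\* = 0.0208 µM, one over 2 times the dimer constant. At A\* the two forms hold equal catalyst, and this symmetric point is my zero.

starting material 10 mM; second substrate 10.0 mM; protic impurity 2.00 mM; enzyme 0.12 µM

    starting material + enzyme ⇌ complex A (K1 = 1000 L mol⁻¹, k1 = 1.8 × 10⁵ L mol⁻¹ s⁻¹)
    complex A → enzyme + target (k2 = 180 s⁻¹)
    second substrate + enzyme ⇌ complex B (K3 = 4700 L mol⁻¹, k3 = 1.2 × 10⁶ L mol⁻¹ s⁻¹)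
    complex B → enzyme + second product (k4 = 980 s⁻¹)
    2 complex A ⇌ resting dimer, settled at all times (K5 = 2.4 × 10⁷ L mol⁻¹)
    starting material + protic impurity → quenched substrate (k6 = 0.27 L mol⁻¹ s⁻¹)

- percentages count the starting material that a species holds: one resting dimer counts as two
- a step written with two of one species runs at k times the square of its concentration and takes two of it each time
- a form made of two catalysts counts as two
- charge of starting material (flask): 10 mM

- the form that holds most of the catalyst when 10 % of the starting material are converted (complex A / complex B / enzyme / resting dimer)
- its share of the catalyst then

**The balance.** I took the complexes as steady. With starting material at 9.00 mM, [A] is 4.50 times the free enzyme concentration, and complex B is 971 L mol⁻¹ times free enzyme times second substrate. Counting the dimer as two gives a quadratic in [A], so the open question is how much second substrate stands.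

**Way one.** I kept second substrate at its charge. Then [A] = 0.0259 µM, or 1.25 on my scale. The dimer holds 26.9 %, less than complex B at 46.7 %.

**Way two.** I let second substrate be consumed. At the start, [A]/[E] is 5.00 and [A] is 0.0270 µM. Step 4 then uses 5.01 mol of second substrate per mol of starting material lost to target and quench together. That leaves 4.99 mM at the asked point. The same balance gives [A] = 0.0315 µM, or 1.51 on the scale. The dimer now holds 39.7 %, ahead of complex B at 28.3 %.

**Which cheats.** Way one cheats, since it freezes a reagent that is consumed faster than starting material. Way two may err mildly the other way: its ratio belongs to the start, when second substrate stood at its charge. I committed to the dimer as resting state, at slightly under 39.7 %.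

**The result.** The forecast said resting dimer at 38 %, remarking of the early rates “so the quench matters”. In the flask, resting dimer holds 38.1 %, complex B 30.5 %, complex A 25.7 % and enzyme 5.71 %.

**Scale reused.** At the asked point, the target rate 20.0 mM h⁻¹ over its rate constant reads [A] = 0.0309 µM, which is 1.49 on the scale, and the shares give 1.48. In the same flask at 0.250 h, complex A's 29.3 % predicts 1.69, and the readings give 1.69. Above A\*, added catalyst goes increasingly into the dimer, and this bends the order in enzyme to 0.77; without the dimer it is 1.1.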